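**Plan**
Numbering follows quinolin-4(1H)-one. Ring A is the N-methoxy-4-pyridone (N1, C2, C3, C4, C4a, C8a), ring B is the carbocycle (C4a, C5, C6, C7, C8, C8a), and the target is (5R).
Cuts: first the methyl of C3–OMe. A formyl helper is then placed on C6, and ring B is cut at C6–C7 and C4a–C5 (retro-[4+2]) to a C8a-vinyl pyridone and (E)-undec-2-enal. The remaining cuts are C7=C8 (Wittig), N1–C2/N1–C8a (O-to-N exchange) and C2–CH2OH (formaldehyde), which leads back to kojic acid.
Enabling feature: the enaminone N1–C8a=C4a–C4=O of ring A makes C4a nucleophilic, and C4a=C8a together with the vinyl group C8=C7 forms a 2-amino-1,3-diene. Once C4a has bonded to C5, C7 becomes the electrophilic end of an N-methoxy vinyliminium unit, and C6 closes onto it.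
Forward order: ring A comes first; kojic acid supplies its five ring carbons, C8 and the C3/C4 oxygens. Ring B comes second, in one step that also brings in the octyl chain.
Stereochemistry: C5, the only stereocentre, is set in the key step by the (S)-diphenylprolinol silyl ether catalyst. The transient centres C4a and C6 are erased by rearomatisation and decarbonylation.

Key step: step 6

Step 1
Reactants: 1 kojic acid
Product: 2 3-hydroxy-2,6-bis(hydroxymethyl)-4H-pyran-4-one
Conditions: 37% aq HCHO, NaOH, H2O, 0 °C to rt; then HCl to pH 2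
Reagents that add atoms: formaldehyde, C=O
Why: Base-mediated hydroxymethylation (Lederer–Manasse type aldol reaction) should take place at the only free carbon ortho to the enolic OH of 1, as is known for kojic acid and its 2-methyl analogue, and it creates the future C2–CH2OH unit.

Step 2
Reactants: 2 3-hydroxy-2,6-bis(hydroxymethyl)-4H-pyran-4-one
Product: 3 6-(hydroxymethyl)-2,2-dimethyl-4H-pyrano[3,2-d][1,3]dioxin-8-one
Conditions: Me2C(OMe)2, p-TsOH·H2O (5 mol %), acetone–DMF, rt
Reagents that add atoms: 2,2-dimethoxypropane, COC(C)(C)OC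
Why: Acid-catalysed transketalisation should engage only the enolic 3-OH and the neighbouring CH2OH, because only this pair can close a six-membered 1,3-dioxine ring (as in the acetonide of pyridoxine), so that the remote CH2OH, the future C8, stays free.

Step 3
Reactants: 3 6-(hydroxymethyl)-2,2-dimethyl-4H-pyrano[3,2-d][1,3]dioxin-8-one
Product: 4 6-(hydroxymethyl)-5-methoxy-2,2-dimethyl-4H-[1,3]dioxino[5,4-b]pyridin-8(5H)-one
Conditions: MeONH2·HCl (3 equiv), pyridine, 90 °C
Reagents that add atoms: O-methylhydroxylamine hydrochloride, CON.Cl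
Why: The pyranone-to-pyridone exchange (conjugate addition of the α-effect nucleophile next to the ring oxygen, ring opening, ring closure, loss of water) is well known for ethers of kojic acid with amines and hydroxylamines and installs N1–OMe while C4a still carries only H.

Step 4
Reactants: 4 6-(hydroxymethyl)-5-methoxy-2,2-dimethyl-4H-[1,3]dioxino[5,4-b]pyridin-8(5H)-one
Product: 5 5-methoxy-2,2-dimethyl-8-oxo-5,8-dihydro-4H-[1,3]dioxino[5,4-b]pyridine-6-carbaldehyde
Conditions: activated MnO2 (10 equiv), CH2Cl2, rt
Reagents that add atoms: none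
Why: Activated MnO2 oxidises heterobenzylic primary alcohols selectively to the aldehydes and leaves the ketal and the N–O bond untouched.

Step 5
Reactants: 5 5-methoxy-2,2-dimethyl-8-oxo-5,8-dihydro-4H-[1,3]dioxino[5,4-b]pyridine-6-carbaldehyde
Product: 6 5-methoxy-2,2-dimethyl-6-vinyl-4H-[1,3]dioxino[5,4-b]pyridin-8(5H)-one
Conditions: Ph3PCH3Br, NaN(SiMe3)2, THF, 0 °C; then added to 5, −78 °C to 0 °C; stored with BHT
Reagents that add atoms: methyltriphenylphosphonium bromide, C[P+](c1ccccc1)(c1ccccc1)c1ccccc1.[Br-]
Why: Wittig methylenation of the non-enolisable aldehyde adds C7, and inverse addition at low temperature keeps the base-sensitive N–OMe group away from excess ylide.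

Step 6
Reactants: 6 5-methoxy-2,2-dimethyl-6-vinyl-4H-[1,3]dioxino[5,4-b]pyridin-8(5H)-one; 7 (E)-undec-2-enal
Product: 9 (5R,6S)-6-formyl acetonide of 3-hydroxy-2-(hydroxymethyl)-1-methoxy-5-octyl-5,6,7,8-tetrahydroquinolin-4(1H)-one, via endo cycloadduct 8 (not isolated)
Conditions: (S)-α,α-diphenylprolinol trimethylsilyl ether (20 mol %), 4-nitrobenzoic acid (20 mol %), 7 (2 equiv), toluene (1 M), BHT (trace), rt to 40 °C; then Et3N (0.2 equiv), rt
Reagents that add atoms: none
Why: Proposed new method: the amine catalyst condenses reversibly with 7 to an E-configured s-trans iminium ion of lowered LUMO energy, C4a of 6 (the terminus with the largest HOMO coefficient of the 2-amino-1,3-diene C4a=C8a(N1)–C8=C7) bonds to its β-carbon C5, the enamine carbon C6 formed thereby closes onto C7 of the transient N-methoxy vinyliminium unit in the same asynchronous [4+2] event or directly afterwards, hydrolysis frees 8 and the catalyst, and the shift of the acidic C4a–H to C8 restores the aromatic pyridone in 9 and makes the sequence irreversible. The closest known reaction types are the iminium-catalysed enantioselective Diels–Alder reaction of 2-vinylindoles with enals and the thermal Diels–Alder reactions of 2-vinyl- and 2-styryl-substituted chromones and 4-quinolones with electron-poor alkenes, which show that the C2=C3 bond of a 4-pyranone or 4-pyridone ring can act as half of a diene, whereas the catalytic asymmetric version on a monocyclic 4-pyridone is not known. Ring B closes in the [4+2] mode, which in the stepwise limit is a 6-endo-trig attack of C6 on C7=C8. C5 is controlled by the catalyst, whose CPh2(OSiMe3) group shields one face of the iminium ion so that C4a adds to the open face of the β-carbon and the (S)-catalyst should lead to (5R), the E geometry of 7 places octyl and formyl trans, and the centres C4a and C6 are erased later. The step needs regioselectivity (C4a to the β-carbon, C7 to the α-carbon), which the donor N1 on C8a and the polarity of the enal secure, and a populated s-cis diene, which is favoured because the other rotamer presses C7 against the N-methoxy group while C4a carries only H; the nucleophilicity of C4a in the push–pull ring is the weak point.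

Step 7
Reactants: 9 (5R,6S)-6-formyl acetonide of 3-hydroxy-2-(hydroxymethyl)-1-methoxy-5-octyl-5,6,7,8-tetrahydroquinolin-4(1H)-one
Product: 10 acetonide of (5R)-3-hydroxy-2-(hydroxymethyl)-1-methoxy-5-octyl-5,6,7,8-tetrahydroquinolin-4(1H)-one
Conditions: RhCl(PPh3)3 (1.1 equiv), toluene, 110 °C
Reagents that add atoms: none
Why: Tsuji–Wilkinson decarbonylation (oxidative addition of the formyl C–H bond, CO extrusion, reductive elimination) removes the helper group under neutral conditions, turns C6 into CH2 and does not touch C5.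

Step 8
Reactants: 10 acetonide of (5R)-3-hydroxy-2-(hydroxymethyl)-1-methoxy-5-octyl-5,6,7,8-tetrahydroquinolin-4(1H)-one
Product: 11 (5R)-3-hydroxy-2-(hydroxymethyl)-1-methoxy-5-octyl-5,6,7,8-tetrahydroquinolin-4(1H)-one
Conditions: 1 M aq HCl, THF, 40 °C
Reagents that add atoms: none
Why: Acid hydrolysis of the isopropylidene ketal frees the enolic 3-OH and the primary alcohol, and neither the N–OMe group nor the non-acidic C5–H is affected.

Step 9
Reactants: 11 (5R)-3-hydroxy-2-(hydroxymethyl)-1-methoxy-5-octyl-5,6,7,8-tetrahydroquinolin-4(1H)-one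
Product: 12 (5R)-2-(hydroxymethyl)-1,3-dimethoxy-5-octyl-5,6,7,8-tetrahydroquinolin-4(1H)-one (target)
Conditions: MeI (1.1 equiv), K2CO3, acetone, rt
Reagents that add atoms: iodomethane, CI
Why: Williamson-type O-methylation with a weak base should be selective for the acidic enolic 3-OH over the primary alcohol, as in the usual etherification of 3-hydroxy-4-pyridones, and completes the target.

**Compound list**
1 | kojic acid, 5-hydroxy-2-(hydroxymethyl)-4H-pyran-4-one | OCc1cc(=O)c(O)co1 | starting material
2 | 3-hydroxy-2,6-bis(hydroxymethyl)-4H-pyran-4-one | OCc1cc(=O)c(O)c(CO)o1 | intermediate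
3 | 6-(hydroxymethyl)-2,2-dimethyl-4H-pyrano[3,2-d][1,3]dioxin-8-one | OCc1cc(=O)c2OC(C)(C)OCc2o1 | intermediate
4 | 6-(hydroxymethyl)-5-methoxy-2,2-dimethyl-4H-[1,3]dioxino[5,4-b]pyridin-8(5H)-one | OCc1cc(=O)c2OC(C)(C)OCc2n1OC | intermediate
5 | 5-methoxy-2,2-dimethyl-8-oxo-5,8-dihydro-4H-[1,3]dioxino[5,4-b]pyridine-6-carbaldehyde | O=Cc1cc(=O)c2OC(C)(C)OCc2n1OC | intermediate
6 | 5-methoxy-2,2-dimethyl-6-vinyl-4H-[1,3]dioxino[5,4-b]pyridin-8(5H)-one | C=Cc1cc(=O)c2OC(C)(C)OCc2n1OC | intermediate
7 | (E)-undec-2-enal | CCCCCCCC/C=C/C=O | starting material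
8 | (4aS,5R,6S)-endo cycloadduct: 6-formyl-1-methoxy-5-octyl-4a,5,6,7-tetrahydroquinolin-4(1H)-one with a C8=C8a double bond, 3-O/2-CH2O acetonide | CCCCCCCC[C@@H]1[C@@H](C=O)CC=C2[C@H]1C(=O)C3=C(COC(C)(C)O3)N2OC | intermediate
9 | (5R,6S)-6-formyl acetonide of 3-hydroxy-2-(hydroxymethyl)-1-methoxy-5-octyl-5,6,7,8-tetrahydroquinolin-4(1H)-one (octyl and formyl trans) | CCCCCCCC[C@@H]1[C@@H](C=O)CCc2c1c(=O)c1OC(C)(C)OCc1n2OC | intermediate
10 | acetonide of (5R)-3-hydroxy-2-(hydroxymethyl)-1-methoxy-5-octyl-5,6,7,8-tetrahydroquinolin-4(1H)-one | CCCCCCCC[C@@H]1CCCc2c1c(=O)c1OC(C)(C)OCc1n2OC | intermediate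
11 | (5R)-3-hydroxy-2-(hydroxymethyl)-1-methoxy-5-octyl-5,6,7,8-tetrahydroquinolin-4(1H)-one | CCCCCCCC[C@@H]1CCCc2c1c(=O)c(O)c(CO)n2OC | intermediate
12 | (5R)-2-(hydroxymethyl)-1,3-dimethoxy-5-octyl-5,6,7,8-tetrahydroquinolin-4(1H)-one | CCCCCCCC[C@@H]1CCCc2c1c(=O)c(OC)c(CO)n2OC | target

Total step count: 9. Longest linear sequence: 9 steps (1 to 12).

**Steps most likely to fail**

Step 6.
- What may go wrong: C4a of the push–pull pyridone may be too weak a nucleophile for the iminium ion. The catalyst is then tied up by reversible aza-Michael addition at C7, the vinyl group polymerises, or a thermal background reaction erodes the facial selectivity.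
- Fallback (known reaction types): ring B is again closed at C6–C7, now by a pericyclic event, and C5 is set afterwards. It sets out from 6 and returns at 10.
- Electrophilic iodination of 6 at C4a (NIS, CF3CO2H 10 mol %, MeCN, rt) should give 7-iodo-5-methoxy-2,2-dimethyl-6-vinyl-4H-[1,3]dioxino[5,4-b]pyridin-8(5H)-one F1.
- The coupling partner is 2-(dec-1-en-2-yl)-4,4,5,5-tetramethyl-1,3,2-dioxaborolane F2, made by Miyaura borylation of commercial 2-bromodec-1-ene (B2pin2, PdCl2(dppf), KOPh, toluene, 50 °C).
- Suzuki–Miyaura coupling of the two (Pd(OAc)2, SPhos, K3PO4, toluene–H2O, 80 °C) should give the triene 7-(dec-1-en-2-yl)-5-methoxy-2,2-dimethyl-6-vinyl-4H-[1,3]dioxino[5,4-b]pyridin-8(5H)-one F3.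
- Heating (o-dichlorobenzene, K2CO3, BHT, 160 °C) should trigger the disrotatory 6π electrocyclisation of C6=C5–C4a=C8a–C8=C7, a sequence known for 3-halo-2-alkenyl chromones and 4-quinolones. It gives the cross-conjugated 1-methoxy-5-octyl-6,7-dihydroquinolin-4(1H)-one acetonide F4.
- A base-mediated proton shift from C6 to C8 then gives the 1-methoxy-5-octyl-7,8-dihydroquinolin-4(1H)-one acetonide F5.
- Asymmetric hydrogenation of the trisubstituted C5=C6 bond ([Ir(cod)(tBu-PHOX)]B[C6H3(CF3)2]4, H2 50 bar, CH2Cl2, rt), with the ligand antipode chosen for (5R), leads to 10.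

Step 7.
- What may go wrong: β-hydride elimination from the secondary alkyl rhodium hydride would move a double bond into ring B and could destroy C5. Oxidative addition at the hindered formyl group could also be slow.
- Fallback: a radical decarboxylation that sets out from 9 and returns at 10.
- Pinnick oxidation (NaClO2, NaH2PO4, 2-methylbut-2-ene, tBuOH–H2O) should give the (5R,6S)-6-carboxylic acid acetonide F6.
- Esterification with 1-hydroxypyridine-2(1H)-thione (DCC, CH2Cl2, dark) gives the (5R,6S)-6-carboxylic acid 2-thioxopyridin-1(2H)-yl ester acetonide F7.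
- Barton decarboxylation (tBuSH, visible light, toluene, rt) replaces the carboxyl group by H without touching C5 and gives 10.

Step 3.
- What may go wrong: conjugate addition and ring opening by the weakly basic methoxyamine may be slow, and the ketal may be lost on prolonged heating.
- Fallback: the N–O unit is introduced in two stages, setting out from 3 and returning at 4.
- The more nucleophilic hydroxylamine (NH2OH·HCl, pyridine, 75 °C), a known exchange on kojic acid ethers, should give 5-hydroxy-6-(hydroxymethyl)-2,2-dimethyl-4H-[1,3]dioxino[5,4-b]pyridin-8(5H)-one F8.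
- Its acidic N–OH is then methylated selectively (MeI, K2CO3, DMF, rt) to give 4.

**Further compounds**
F1 | step 6 | 7-iodo-5-methoxy-2,2-dimethyl-6-vinyl-4H-[1,3]dioxino[5,4-b]pyridin-8(5H)-one | C=Cc1c(I)c(=O)c2OC(C)(C)OCc2n1OC
F2 | step 6 | 2-(dec-1-en-2-yl)-4,4,5,5-tetramethyl-1,3,2-dioxaborolane | C=C(CCCCCCCC)B1OC(C)(C)C(C)(C)O1
F3 | step 6 | 7-(dec-1-en-2-yl)-5-methoxy-2,2-dimethyl-6-vinyl-4H-[1,3]dioxino[5,4-b]pyridin-8(5H)-one | C=Cc1c(C(=C)CCCCCCCC)c(=O)c2OC(C)(C)OCc2n1OC
F4 | step 6 | 1-methoxy-5-octyl-6,7-dihydroquinolin-4(1H)-one acetonide (C4a=C5 and C8=C8a double bonds) | CCCCCCCCC1=C2C(=O)C3=C(COC(C)(C)O3)N(OC)C2=CCC1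
F5 | step 6 | 1-methoxy-5-octyl-7,8-dihydroquinolin-4(1H)-one acetonide (C5=C6 double bond) | CCCCCCCCC1=CCCc2c1c(=O)c1OC(C)(C)OCc1n2OC
F6 | step 7 | (5R,6S)-6-carboxylic acid acetonide | CCCCCCCC[C@@H]1[C@@H](C(=O)O)CCc2c1c(=O)c1OC(C)(C)OCc1n2OC
F7 | step 7 | (5R,6S)-6-carboxylic acid 2-thioxopyridin-1(2H)-yl ester acetonide | CCCCCCCC[C@@H]1[C@@H](C(=O)On3ccccc3=S)CCc2c1c(=O)c1OC(C)(C)OCc1n2OC
F8 | step 3 | 5-hydroxy-6-(hydroxymethyl)-2,2-dimethyl-4H-[1,3]dioxino[5,4-b]pyridin-8(5H)-one | OCc1cc(=O)c2OC(C)(C)OCc2n1O
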